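**Strategy.** The bicyclo[3.3.1]nonane core (C1 carbinol bridgehead, C2–C3 epoxide, C4, C5, C6, C7–N, C8, C9 ketone) hides two retrons: the tertiary α-ketol C9(=O)–C1(OH) and, behind the epoxide, a cis C2=C3 alkene. One flask therefore closes both rings of an acyclic keto-aldehyde diene: a carbene-catalysed crossed benzoin joins aldehyde C9 to the C1 vinyl ketone (ring B), then ruthenium ring-closing metathesis joins the C2 and C3 vinyl termini (ring A, C1–C5 plus C9). The linear precursor comes from L-aspartic acid, an acetyl oxazolidinone and acrolein; N-acylation and a hydroxyl-directed epoxidation of the new C2=C3 bond finish the synthesis.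

Key step: step 11

Remark on numbering: the core is numbered as bicyclo[3.3.1]nonane (C1 C–OH bridgehead, C2/C3 epoxide, C4 CHOH, C5 CH bridgehead, C6 CHOH, C7 CHN, C8 CH2, C9 C=O); in open-chain intermediates "future Cn" means these atoms.
Assumption: compounds 1, 4, 9, 18 and 21 are taken as commercial.

Step 1
Reactants: 1 N-Boc-L-aspartic acid 1-benzyl ester
Product: 2 benzyl (2S)-2-(Boc-amino)-4-[methoxy(methyl)amino]-4-oxobutanoate
Conditions: MeNH(OMe)·HCl, EDC·HCl, HOBt, N-methylmorpholine, CH2Cl2, 0 °C → rt
Reagents that add atoms: N,O-dimethylhydroxylamine hydrochloride, CNOC.Cl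
Why: carbodiimide/HOBt amide coupling of the only free carboxyl group gives the Weinreb amide that later becomes the C1 vinyl ketone; the L-configured carbon (future C7) is not involved.

Step 2
Reactants: 2 benzyl ester Weinreb amide
Product: 3 (2S)-2-(Boc-amino)-4-[methoxy(methyl)amino]-4-oxobutanoic acid
Conditions: H2 (1 atm), Pd/C, EtOAc, rt
Reagents that add atoms: none
Why: catalytic hydrogenolysis of the benzyl ester frees the α-carboxyl group and should leave the carbamate and the N–O bond of the Weinreb amide intact under these mild conditions.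

Step 3
Reactants: 3 Weinreb acid; 4 (4S)-3-acetyl-4-benzyl-1,3-oxazolidin-2-one
Product: 6 β-keto imide tert-butyl N-[(3S)-6-[(4S)-4-benzyl-2-oxo-1,3-oxazolidin-3-yl]-1-[methoxy(methyl)amino]-1,4,6-trioxohexan-3-yl]carbamate, via acyl imidazolide 5 (not isolated)
Conditions: 3, 1,1'-carbonyldiimidazole, THF, 0 °C → rt; separately 4, LiN(SiMe3)2 (3.2 equiv), THF, −78 °C; imidazolide solution added at −78 °C; aq. NH4Cl
Reagents that add atoms: none
Why: Claisen-type C-acylation of the lithium enolate of the acetyl imide by the acyl imidazolide should give the β-keto imide, the excess enolate serving as base for the carbamate N–H and the acidic product, while urethane protection and −78 °C guard the future C7 against racemisation.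

Step 4
Reactants: 6 β-keto imide
Product: 7 (3S,4R)-β-hydroxy imide
Conditions: LiAlH(O-t-Bu)3, EtOH, −78 °C
Reagents that add atoms: none
Why: chelation-controlled (Cram-chelate) hydride reduction of an N-carbamoyl α-amino ketone, in which the metal-bridged carbamate and ketone expose the face anti to the CH2 side chain, so the new carbinol (future C6) should form anti to nitrogen, as the cis C6–O/C7–N pair of ring B requires.

Step 5
Reactants: 7 β-hydroxy imide
Product: 8 C6 tert-butyldimethylsilyl ether
Conditions: TBSOTf, 2,6-lutidine, CH2Cl2, −78 °C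
Reagents that add atoms: tert-butyldimethylsilyl triflate, CC(C)(C)[Si](C)(C)OS(=O)(=O)C(F)(F)F
Why: silylation of the secondary alcohol with the silyl triflate and a hindered pyridine base is fast at −78 °C, blocks retro-aldol of the β-hydroxy imide and should leave the carbamate intact.

Step 6
Reactants: 8 silyloxy imide; 9 acrolein
Product: 10 (3S,4R,5R,6R) syn-aldol adduct
Conditions: Bu2BOTf (2.5 equiv), i-Pr2NEt, CH2Cl2, −78 → 0 °C; 9, −78 → 0 °C; pH 7 buffer, MeOH, H2O2
Reagents that add atoms: none
Why: Evans syn aldol, in which the Z-configured dibutylboron enolate of the (4S)-benzyl oxazolidinone imide meets acrolein in a Zimmerman–Traxler chair on the face away from the benzyl group, which should set the future C5 and C4 together (syn, auxiliary-controlled) and bring in the C3 vinyl terminus.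

Step 7
Reactants: 10 aldol adduct
Product: 11 bis-silyl ether
Conditions: TBSOTf, 2,6-lutidine, CH2Cl2, −78 °C
Reagents that add atoms: tert-butyldimethylsilyl triflate, CC(C)(C)[Si](C)(C)OS(=O)(=O)C(F)(F)F
Why: silylation of the allylic alcohol (future C4–OH) protects it against the later Grignard and oxidation steps and removes the retro-aldol pathway of the imide.

Step 8
Reactants: 11 bis-silyl imide
Product: 12 primary alcohol (future C9 as CH2OH)
Conditions: NaBH4, THF–H2O (4:1), 0 °C → rt
Reagents that add atoms: none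
Why: borohydride in wet THF reduces the exocyclic imide carbonyl chemoselectively to the primary alcohol and releases the auxiliary, while Weinreb amide and carbamate are inert to NaBH4.

Step 9
Reactants: 12 hydroxy Weinreb amide
Product: 13 hydroxy vinyl ketone
Conditions: CH2=CHMgBr (5 equiv), THF, −20 → 0 °C; inverse quench into cold aq. HCl
Reagents that add atoms: vinylmagnesium bromide, C=C[Mg]Br
Why: Grignard addition to the Weinreb amide stops at the chelated tetrahedral intermediate (excess reagent first deprotonates O–H and N–H), which collapses to the vinyl ketone only on the cold acidic quench that also keeps the released N,O-dimethylhydroxylamine protonated so that it cannot add to the enone.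

Step 10
Reactants: 13 hydroxy vinyl ketone
Product: 14 keto-aldehyde diene
Conditions: Dess–Martin periodinane, NaHCO3, CH2Cl2, 0 °C → rt; used at once
Reagents that add atoms: none
Why: Dess–Martin oxidation of the primary alcohol under buffered conditions should give the α-branched aldehyde (C9) without epimerising C5 or touching the enone.

Step 11
Reactants: 14 keto-aldehyde diene
Product: 16 bicyclo[3.3.1]non-2-en-9-one ketol, via monocyclic ketol 15 (not isolated)
Conditions: 2-(C6F5)-6,7-dihydro-5H-pyrrolo[2,1-c][1,2,4]triazol-2-ium BF4 (20 mol %), i-Pr2NEt (20 mol %), THF, 23 °C; then AcOH (40 mol %), toluene, (SIMes)(PCy3)Cl2Ru=CHPh (second-generation Grubbs catalyst, SIMes = 1,3-dimesitylimidazolidin-2-ylidene, 10 mol %), 70 °C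
Reagents that add atoms: none
Why: the triazolylidene adds to aldehyde C9 to give the Breslow acyl-anion equivalent, which attacks the C1 ketone in a 6-exo-trig closure of ring B (crossed aldehyde–ketone benzoin, the closest known reaction type) and releases the carbene; after the carbene is returned to its azolium salt with acetic acid so that the two catalysts do not meet, the ruthenium alkylidene engages the two vinyl groups through a ruthenacyclobutane and closes ring A as a cyclohexene by ring-closing metathesis with loss of ethene. C1 is the only new stereocentre: in the chair transition state the C5 side chain and C6–OTBS are equatorial, the C1 vinyl group should go equatorial and the forming alkoxide axial, where it is hydrogen-bonded to the axial NHBoc, so vinyl and C5 side chain end up cis. The benzoin is reversible under the carbene, C5 stays epimerisable next to the carbonyl with its trans relation to C6–OTBS thermodynamically preferred, and only the cis ketol can reach the 1,3-diaxial conformer that metathesis needs, so the second closure proof-reads the first. The step needs 1,2- instead of 1,4-addition to the vinyl ketone, which the ring sizes secure (six- against eight-membered), and carbene attack at the aldehyde in preference to conjugate addition, which the intramolecular rate and the weakly nucleophilic C6F5-triazolylidene should favour.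

Step 12
Reactants: 16 protected bicyclic ketol
Product: 17 (1S,4R,5R,6R,7S)-7-amino-1,4,6-trihydroxybicyclo[3.3.1]non-2-en-9-one hydrochloride
Conditions: methanolic HCl, 0 °C → rt
Reagents that add atoms: hydrogen chloride, Cl
Why: acid cleaves the carbamate (loss of the tert-butyl cation, decarboxylation) and both silyl ethers (methanolysis) in one operation, and the β-hydroxy ketone units cannot dehydrate because either alkene would sit at a bridgehead.

Step 13
Reactants: 18 hex-5-enenitrile
Product: 20 undec-1-en-6-one, via N-magnesio ketimine 19 (not isolated)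
Conditions: n-C5H11MgBr, Et2O, reflux; then aq. HCl, rt
Reagents that add atoms: pentylmagnesium bromide, CCCCC[Mg]Br; water, O
Why: Grignard addition to the nitrile gives the N-magnesio ketimine, which cannot add a second equivalent and is hydrolysed to the ketone on acidic work-up, the terminal alkene being inert.

Step 14
Reactants: 20 undec-1-en-6-one; 21 acrylic acid
Product: 22 (2E)-7-oxododec-2-enoic acid
Conditions: (SIMes)Cl2Ru=CH(2-i-PrO-C6H4) (second-generation Hoveyda–Grubbs catalyst, 3 mol %), CH2Cl2, 40 °C
Reagents that add atoms: none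
Why: olefin cross-metathesis between a terminal alkene and the electron-poor acrylic acid (used in excess) is selective for the hetero-coupled product and should give the E-configured 2-enoic acid under thermodynamic control.

Step 15
Reactants: 17 amino triol hydrochloride; 22 (2E)-7-oxododec-2-enoic acid
Product: 23 (2E)-7-oxo-N-[(1S,4R,5R,6R,7S)-1,4,6-trihydroxy-9-oxobicyclo[3.3.1]non-2-en-7-yl]dodec-2-enamide
Conditions: EDC·HCl, HOBt, i-Pr2NEt, DMF, 0 °C → rt
Reagents that add atoms: none
Why: carbodiimide/HOBt amide coupling is chemoselective for the primary amine over the three hydroxyl groups, the base serving only to free the amine from its hydrochloride.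

Step 16
Reactants: 23 alkene amide
Product: 24 target
Conditions: VO(acac)2 (5 mol %), t-BuOOH, CH2Cl2, 0 °C → rt
Reagents that add atoms: tert-butyl hydroperoxide, CC(C)(C)OO
Why: vanadium-catalysed hydroxyl-directed epoxidation, in which the vanadate ester of the pseudoaxial allylic C4–OH delivers oxygen to the exo face of the C2=C3 bond (also the face not shielded by ring B), should set C2 and C3 syn to C4–OH, while the conjugated amide alkene is electron-poor and has no directing group.

**Compound list**

1 | N-Boc-L-aspartic acid 1-benzyl ester, (3S)-4-(benzyloxy)-3-[(tert-butoxycarbonyl)amino]-4-oxobutanoic acid | OC(=O)C[C@H](NC(=O)OC(C)(C)C)C(=O)OCc1ccccc1 | starting material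
2 | benzyl (2S)-2-[(tert-butoxycarbonyl)amino]-4-[methoxy(methyl)amino]-4-oxobutanoate | CON(C)C(=O)C[C@H](NC(=O)OC(C)(C)C)C(=O)OCc1ccccc1 | intermediate
3 | (2S)-2-[(tert-butoxycarbonyl)amino]-4-[methoxy(methyl)amino]-4-oxobutanoic acid | CON(C)C(=O)C[C@H](NC(=O)OC(C)(C)C)C(=O)O | intermediate
4 | (4S)-3-acetyl-4-benzyl-1,3-oxazolidin-2-one | CC(=O)N1[C@@H](Cc2ccccc2)COC1=O | starting material
5 | tert-butyl N-[(2S)-1-(1H-imidazol-1-yl)-4-[methoxy(methyl)amino]-1,4-dioxobutan-2-yl]carbamate | CON(C)C(=O)C[C@H](NC(=O)OC(C)(C)C)C(=O)n1ccnc1 | intermediate (not isolated)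
6 | tert-butyl N-[(3S)-6-[(4S)-4-benzyl-2-oxo-1,3-oxazolidin-3-yl]-1-[methoxy(methyl)amino]-1,4,6-trioxohexan-3-yl]carbamate | CON(C)C(=O)C[C@H](NC(=O)OC(C)(C)C)C(=O)CC(=O)N1[C@@H](Cc2ccccc2)COC1=O | intermediate
7 | tert-butyl N-[(3S,4R)-6-[(4S)-4-benzyl-2-oxo-1,3-oxazolidin-3-yl]-4-hydroxy-1-[methoxy(methyl)amino]-1,6-dioxohexan-3-yl]carbamate | CON(C)C(=O)C[C@H](NC(=O)OC(C)(C)C)[C@H](O)CC(=O)N1[C@@H](Cc2ccccc2)COC1=O | intermediate
8 | tert-butyl N-[(3S,4R)-6-[(4S)-4-benzyl-2-oxo-1,3-oxazolidin-3-yl]-4-[(tert-butyldimethylsilyl)oxy]-1-[methoxy(methyl)amino]-1,6-dioxohexan-3-yl]carbamate | CON(C)C(=O)C[C@H](NC(=O)OC(C)(C)C)[C@H](O[Si](C)(C)C(C)(C)C)CC(=O)N1[C@@H](Cc2ccccc2)COC1=O | intermediate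
9 | acrolein (prop-2-enal) | C=CC=O | starting material
10 | tert-butyl N-[(3S,4R,5R,6R)-5-[(4S)-4-benzyl-2-oxo-1,3-oxazolidine-3-carbonyl]-4-[(tert-butyldimethylsilyl)oxy]-6-hydroxy-1-[methoxy(methyl)amino]-1-oxooct-7-en-3-yl]carbamate | CON(C)C(=O)C[C@H](NC(=O)OC(C)(C)C)[C@H](O[Si](C)(C)C(C)(C)C)[C@@H]([C@H](O)C=C)C(=O)N1[C@@H](Cc2ccccc2)COC1=O | intermediate
11 | tert-butyl N-[(3S,4R,5R,6R)-5-[(4S)-4-benzyl-2-oxo-1,3-oxazolidine-3-carbonyl]-4,6-bis[(tert-butyldimethylsilyl)oxy]-1-[methoxy(methyl)amino]-1-oxooct-7-en-3-yl]carbamate | CON(C)C(=O)C[C@H](NC(=O)OC(C)(C)C)[C@H](O[Si](C)(C)C(C)(C)C)[C@@H]([C@H](O[Si](C)(C)C(C)(C)C)C=C)C(=O)N1[C@@H](Cc2ccccc2)COC1=O | intermediate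
12 | tert-butyl N-[(3S,4R,5R,6R)-4,6-bis[(tert-butyldimethylsilyl)oxy]-5-(hydroxymethyl)-1-[methoxy(methyl)amino]-1-oxooct-7-en-3-yl]carbamate | CON(C)C(=O)C[C@H](NC(=O)OC(C)(C)C)[C@H](O[Si](C)(C)C(C)(C)C)[C@@H]([C@H](O[Si](C)(C)C(C)(C)C)C=C)CO | intermediate
13 | tert-butyl N-[(5S,6R,7R,8R)-6,8-bis[(tert-butyldimethylsilyl)oxy]-7-(hydroxymethyl)-3-oxodeca-1,9-dien-5-yl]carbamate | C=CC(=O)C[C@H](NC(=O)OC(C)(C)C)[C@H](O[Si](C)(C)C(C)(C)C)[C@@H]([C@H](O[Si](C)(C)C(C)(C)C)C=C)CO | intermediate
14 | tert-butyl N-[(5S,6R,7R,8R)-6,8-bis[(tert-butyldimethylsilyl)oxy]-7-formyl-3-oxodeca-1,9-dien-5-yl]carbamate | C=CC(=O)C[C@H](NC(=O)OC(C)(C)C)[C@H](O[Si](C)(C)C(C)(C)C)[C@@H]([C@H](O[Si](C)(C)C(C)(C)C)C=C)C=O | intermediate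
15 | tert-butyl N-[(1S,2R,3R,5S)-2-[(tert-butyldimethylsilyl)oxy]-3-{(1R)-1-[(tert-butyldimethylsilyl)oxy]prop-2-en-1-yl}-5-ethenyl-5-hydroxy-4-oxocyclohexyl]carbamate | CC(C)(C)OC(=O)N[C@H]1C[C@@](C=C)(O)C(=O)[C@H]([C@H](O[Si](C)(C)C(C)(C)C)C=C)[C@H]1O[Si](C)(C)C(C)(C)C | intermediate (not isolated)
16 | tert-butyl N-[(1S,4R,5R,6R,7S)-4,6-bis[(tert-butyldimethylsilyl)oxy]-1-hydroxy-9-oxobicyclo[3.3.1]non-2-en-7-yl]carbamate | CC(C)(C)OC(=O)N[C@H]1C[C@@]2(O)C(=O)[C@H]([C@H](O[Si](C)(C)C(C)(C)C)C=C2)[C@H]1O[Si](C)(C)C(C)(C)C | intermediate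
17 | (1S,4R,5R,6R,7S)-7-amino-1,4,6-trihydroxybicyclo[3.3.1]non-2-en-9-one hydrochloride | N[C@H]1C[C@@]2(O)C(=O)[C@H]([C@H](O)C=C2)[C@H]1O.Cl | intermediate
18 | hex-5-enenitrile | C=CCCCC#N | starting material
19 | N-(bromomagnesio)undec-1-en-6-imine | C=CCCCC(=N[Mg]Br)CCCCC | intermediate (not isolated)
20 | undec-1-en-6-one | C=CCCCC(=O)CCCCC | intermediate
21 | acrylic acid | C=CC(=O)O | starting material
22 | (2E)-7-oxododec-2-enoic acid | CCCCCC(=O)CCC/C=C/C(=O)O | intermediate
23 | (2E)-7-oxo-N-[(1S,4R,5R,6R,7S)-1,4,6-trihydroxy-9-oxobicyclo[3.3.1]non-2-en-7-yl]dodec-2-enamide | CCCCCC(=O)CCC/C=C/C(=O)N[C@H]1C[C@@]2(O)C(=O)[C@H]([C@H](O)C=C2)[C@H]1O | intermediate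
24 | target | CCCCCC(=O)CCC/C=C/C(=O)N[C@H]1C[C@@]2(O)C(=O)[C@H]([C@H](O)[C@@H]3O[C@@H]32)[C@H]1O | target

**Step count.** Total: 16 steps. Longest linear sequence: 14 steps (steps 1–12, 15, 16).

**Steps most likely to fail**

Step 11 (key step). What may go wrong: conjugate addition of the carbene to the terminal enone with oligomerisation, base-induced aza-Michael closure of the carbamate onto the enone, incomplete facial control at C1, or stalling of the metathesis because the 1,3-diaxial conformer is thinly populated. Fallback (medium ring first, then transannular stitch): setting out from 14, ring-closing metathesis with the second-generation Hoveyda–Grubbs catalyst at high dilution would first close the eight-membered ring and give the (Z)-cyclooctenone aldehyde F1, in which the enone is no longer terminal. A triazolium-derived carbene would then effect a transannular crossed benzoin, for which only the geometry leading to the bicyclo[3.3.1] ketol is available, and the route is rejoined at 16.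

Step 6. What may go wrong: loss of the β-silyloxy group from the enolate, polymerisation or conjugate addition of acrolein, and erosion of facial selectivity by the neighbouring stereocentres. Fallback (masked acrolein): setting out from 8, the same boron enolate would be combined with 3-(phenylselanyl)propanal to give the selenide aldol adduct F2. Oxidation with H2O2 and syn-elimination of the selenoxide away from the carbinol would unveil the vinyl group and return the route at 10.

Step 4. What may go wrong: poor anti/syn discrimination in the hydride delivery, or competing attack on the imide. Fallback (catalyst-controlled hydrogenation before the auxiliary is attached): setting out from 3 through imidazolide 5, magnesium monobenzyl malonate would give the β-keto benzyl ester F3. Hydrogenation with RuBr2[(S)-BINAP] would set the carbinol in the hydroxy ester F4 (the sense follows from the usual BINAP–ruthenium β-keto ester model; substrate bias opposes it, so selectivity may be moderate). Silylation to the silyl ether F5, hydrogenolysis to the acid F6, activation as the mixed pivalic anhydride F7 and N-acylation of lithiated (4S)-4-benzyl-1,3-oxazolidin-2-one would return the route at 8.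

**Further compounds**

F1 | step 11 | tert-butyl N-[(1S,2R,3R,4R,5Z)-2,4-bis[(tert-butyldimethylsilyl)oxy]-3-formyl-7-oxocyclooct-5-en-1-yl]carbamate | CC(C)(C)OC(=O)N[C@H]1CC(=O)/C=C\[C@@H](O[Si](C)(C)C(C)(C)C)[C@@H](C=O)[C@H]1O[Si](C)(C)C(C)(C)C
F2 | step 6 | tert-butyl N-[(3S,4R,5R,6R)-5-[(4S)-4-benzyl-2-oxo-1,3-oxazolidine-3-carbonyl]-4-[(tert-butyldimethylsilyl)oxy]-6-hydroxy-1-[methoxy(methyl)amino]-1-oxo-8-(phenylselanyl)octan-3-yl]carbamate | CON(C)C(=O)C[C@H](NC(=O)OC(C)(C)C)[C@H](O[Si](C)(C)C(C)(C)C)[C@@H]([C@H](O)CC[Se]c1ccccc1)C(=O)N1[C@@H](Cc2ccccc2)COC1=O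
F3 | step 4 | benzyl (4S)-4-[(tert-butoxycarbonyl)amino]-6-[methoxy(methyl)amino]-3,6-dioxohexanoate | CON(C)C(=O)C[C@H](NC(=O)OC(C)(C)C)C(=O)CC(=O)OCc1ccccc1
F4 | step 4 | benzyl (3R,4S)-4-[(tert-butoxycarbonyl)amino]-3-hydroxy-6-[methoxy(methyl)amino]-6-oxohexanoate | CON(C)C(=O)C[C@H](NC(=O)OC(C)(C)C)[C@H](O)CC(=O)OCc1ccccc1
F5 | step 4 | benzyl (3R,4S)-4-[(tert-butoxycarbonyl)amino]-3-[(tert-butyldimethylsilyl)oxy]-6-[methoxy(methyl)amino]-6-oxohexanoate | CON(C)C(=O)C[C@H](NC(=O)OC(C)(C)C)[C@H](O[Si](C)(C)C(C)(C)C)CC(=O)OCc1ccccc1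
F6 | step 4 | (3R,4S)-4-[(tert-butoxycarbonyl)amino]-3-[(tert-butyldimethylsilyl)oxy]-6-[methoxy(methyl)amino]-6-oxohexanoic acid | CON(C)C(=O)C[C@H](NC(=O)OC(C)(C)C)[C@H](O[Si](C)(C)C(C)(C)C)CC(=O)O
F7 | step 4 | (3R,4S)-4-[(tert-butoxycarbonyl)amino]-3-[(tert-butyldimethylsilyl)oxy]-6-[methoxy(methyl)amino]-6-oxohexanoic 2,2-dimethylpropanoic anhydride | CON(C)C(=O)C[C@H](NC(=O)OC(C)(C)C)[C@H](O[Si](C)(C)C(C)(C)C)CC(=O)OC(=O)C(C)(C)C
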